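## Retrosynthetic overview

1. The strategy rests on ring D (C11–C15–C16–C13–C12) of the bicyclo[3.2.1]octene. C16 carries the C17 methylene and is bonded to bridgehead C13, which is alpha to the C12 oxygen, and C16 reaches C11 through C15. The C13–C16 bond is therefore cut to a C12=C13 silyl enol ether and a C16≡C17 alkyne on a C11–C15 chain (gold, 5-exo-dig), with C15=O and C12–OH adjusted afterwards.
2. Enol silane 25 comes from β,γ-enone 18 and ynal 19: aldol at C11 (C11–C15), O-silylation, alkyne desilylation, kinetic C13 enolisation.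
3. Enone 18 comes from anisole 15 (ring C aromatic, 12-OMe) by Birch reduction, acetylation and enol ether hydrolysis.
4. Anisole 15 comes from vinyl carbinol 9: ring B by Friedel–Crafts closure C7–C8, hydroboration at C6, then oxidation/reduction to set C1 and C6.
5. Carbinol 9 comes from dione 1 and aryl bromide 2: arylation (C9–C10), CBS desymmetrisation (C10), gem-dimethylation (C4), vinyl addition (C5–C6). Ring order: A and C are bought, B is closed in step 6, D in step 18.

Key step: step 18

Numbering: the terpenoid numbering of the target is used throughout. Ring A = C1–C5, C10; ring B = C5–C10; ring C = C8, C9, C11–C14; ring D = C11, C12, C13, C16, C15; C17 = methylene carbon; C18/C19 = methyls on C4; C20 = methyl on C10.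

Assumption: in the CBS reduction of 3, hydride should add to the carbonyl face anti to the aryl group. If the other diastereomer predominates, the (R)-catalyst is used instead; it gives the same C10 configuration, and the carbinol centre is re-set in steps 9–10 either way.

Remark: C15 ends as a ketone. The route is drawn for the 15S epimer expected from step 14; a 15R epimer, if formed, can be taken through the same steps.

## Route

Step 1
Reactants: 1 2-methylcyclohexane-1,3-dione; 2 3-bromoanisole
Product: 3 2-(3-methoxyphenyl)-2-methylcyclohexane-1,3-dione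
Conditions: Pd(OAc)2 (cat.), t-BuXPhos (cat.), K3PO4, 1,4-dioxane, 90 °C
Reagents that add atoms: none
Why: Palladium-catalysed α-arylation of a 1,3-diketone enolate; the 2-methyl dione has one acidic site, so the quaternary carbon (future C10, with C20 and the C9 ipso carbon of ring C) should form without regiochemical choice, and no stereocentre arises.

Step 2
Reactants: 3 2-(3-methoxyphenyl)-2-methylcyclohexane-1,3-dione
Product: 4 (2R,3R)-3-hydroxy-2-(3-methoxyphenyl)-2-methylcyclohexan-1-one
Conditions: (S)-Me-CBS oxazaborolidine (20 mol %), catecholborane, toluene, −78 to −40 °C; chromatography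
Reagents that add atoms: none
Why: Corey–Bakshi–Shibata reduction used as an enantiotopic-group desymmetrisation; the catalyst should give the R carbinol (quaternary carbon as the large group) at the carbonyl whose reacting face is anti to the aryl group, which fixes the quaternary centre as R (future C10), and the minor diastereomer (opposite C10) is removed by chromatography.

Step 3
Reactants: 4 (2R,3R)-3-hydroxy-2-(3-methoxyphenyl)-2-methylcyclohexan-1-one
Product: 5 (2R,3R)-3-(tert-butyldimethylsilyloxy)-2-(3-methoxyphenyl)-2-methylcyclohexan-1-one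
Conditions: TBSOTf, 2,6-lutidine, CH2Cl2, −78 to 0 °C
Reagents that add atoms: tert-butyldimethylsilyl triflate, CC(C)(C)[Si](C)(C)OS(=O)(=O)C(F)(F)F
Why: Silylation of a hindered secondary alcohol with a silyl triflate under non-basic conditions, which avoids retro-aldol opening of the β-hydroxy ketone; no stereocentre is touched.

Step 4
Reactants: 5 (2R,3R)-3-(tert-butyldimethylsilyloxy)-2-(3-methoxyphenyl)-2-methylcyclohexan-1-one
Product: 7 (2R,3R)-3-(tert-butyldimethylsilyloxy)-2-(3-methoxyphenyl)-2,6,6-trimethylcyclohexan-1-one, via monomethyl ketone 6 (not isolated)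
Conditions: KOt-Bu (3 equiv), MeI (excess), THF, 0 °C to rt
Reagents that add atoms: iodomethane, CI
Why: Exhaustive enolate alkylation; the ketone can enolise only toward C6 of the cyclohexanone (the other α-carbon is quaternary), so two successive methylations should give the gem-dimethyl group (future C4, C18, C19) without touching a stereocentre.

Step 5
Reactants: 7 (2R,3R)-3-(tert-butyldimethylsilyloxy)-2-(3-methoxyphenyl)-2,6,6-trimethylcyclohexan-1-one; 8 vinylmagnesium bromide
Product: 9 (2R,3R)-3-(tert-butyldimethylsilyloxy)-2-(3-methoxyphenyl)-2,6,6-trimethyl-1-vinylcyclohexan-1-ol (carbinol centre not controlled)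
Conditions: anhydrous CeCl3, THF, −78 to 0 °C, then rt
Reagents that add atoms: none
Why: Organocerium 1,2-addition to a non-enolisable, doubly neopentyl ketone (no enolisation or β-hydride reduction can compete); the vinyl group brings C6 and C7, and the new carbinol configuration is immaterial because this carbon becomes sp2 in step 6.

Step 6
Reactants: 9 (2R,3R)-3-(tert-butyldimethylsilyloxy)-2-(3-methoxyphenyl)-2,6,6-trimethyl-1-vinylcyclohexan-1-ol
Product: 10 (1R)-1-(tert-butyldimethylsilyloxy)-12-methoxypodocarpa-5,8,11,13-tetraene (C1–O trans to C20)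
Conditions: BF3·OEt2 (0.3 equiv), 4 Å MS, CH2Cl2, −40 to 0 °C
Reagents that add atoms: none
Why: Intramolecular Friedel–Crafts allylation (SN1′); the tertiary allylic alcohol ionises to an allyl cation whose primary terminus C7 is attacked by the anisole carbon para to methoxy (C8) through a six-membered transition state, closing ring B with a C5=C6 double bond, while attack at the tertiary terminus would need a four-membered ring.

Step 7
Reactants: 10 (1R)-1-(tert-butyldimethylsilyloxy)-12-methoxypodocarpa-5,8,11,13-tetraene
Product: 12 (1R,5R,6R,10R)-1-(tert-butyldimethylsilyloxy)-12-methoxypodocarpa-8,11,13-trien-6-ol, via C6 alkylborane 11 (not isolated)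
Conditions: BH3·THF, THF, 0 °C to rt; then NaOH, H2O2, 0 to 40 °C
Reagents that add atoms: hydrogen peroxide, OO
Why: Hydroboration–oxidation (anti-Markovnikov, syn); boron goes to C6 and hydrogen to C5 on the face opposite the axial C20 methyl and the axial C4 methyl, which sets H5 trans to C20 (trans A/B fusion) and gives the equatorial 6-alcohol.

Step 8
Reactants: 12 (1R,5R,6R,10R)-1-(tert-butyldimethylsilyloxy)-12-methoxypodocarpa-8,11,13-trien-6-ol
Product: 13 (1R,5R,6R,10R)-12-methoxypodocarpa-8,11,13-triene-1,6-diol
Conditions: TBAF, THF, 60 °C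
Reagents that add atoms: none
Why: Fluoride cleavage of the hindered secondary silyl ether; nothing else in the molecule is fluoride-sensitive and no stereocentre is touched.

Step 9
Reactants: 13 (1R,5R,6R,10R)-12-methoxypodocarpa-8,11,13-triene-1,6-diol
Product: 14 (5R,10R)-12-methoxypodocarpa-8,11,13-triene-1,6-dione
Conditions: Dess–Martin periodinane, CH2Cl2, rt; under argon, used at once
Reagents that add atoms: none
Why: Dess–Martin oxidation of both secondary alcohols; C5 becomes α to the C6 ketone, but the trans-fused isomer is the thermodynamic one, so the centre set in step 7 should hold.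

Step 10
Reactants: 14 (5R,10R)-12-methoxypodocarpa-8,11,13-triene-1,6-dione
Product: 15 (1S,5R,6S,10R)-12-methoxypodocarpa-8,11,13-triene-1,6-diol (both hydroxyls cis to C20)
Conditions: NaBH4, MeOH/CH2Cl2, 0 °C to rt
Reagents that add atoms: none
Why: Borohydride reduction under steric approach control in the rigid trans-fused tricycle; at C6 the axial path is closed by the syn-axial C20 and C4 methyls, so hydride enters equatorially and gives the axial alcohol cis to C20, and at C1 hydride adds axially from the face opposite C20 (the equatorial path is blocked by C20 and the peri C11–H), giving the equatorial alcohol cis to C20.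

Step 11
Reactants: 15 (1S,5R,6S,10R)-12-methoxypodocarpa-8,11,13-triene-1,6-diol
Product: 16 (1S,5R,6S,10R)-12-methoxypodocarpa-8,12-diene-1,6-diol
Conditions: Li, NH3(l), THF, t-BuOH, −78 to −33 °C; NH4Cl
Reagents that add atoms: none
Why: Birch reduction; the two unsubstituted, para-related ring carbons C11 and C14 are protonated, leaving the tetrasubstituted C8=C9 alkene and the C12=C13 methyl enol ether, and the homobenzylic C–O bonds (as alkoxides) are not cleaved.

Step 12
Reactants: 16 (1S,5R,6S,10R)-12-methoxypodocarpa-8,12-diene-1,6-diol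
Product: 17 (1S,5R,6S,10R)-12-methoxypodocarpa-8,12-diene-1,6-diyl diacetate
Conditions: Ac2O, DMAP (cat.), pyridine, rt to 40 °C
Reagents that add atoms: acetic anhydride, CC(=O)OC(C)=O
Why: DMAP-catalysed acetylation of both alcohols (the axial C6 hydroxyl needs the catalyst); it is done while ring C is still the base-stable enol ether, so the later β,γ-enone never meets base.

Step 13
Reactants: 17 (1S,5R,6S,10R)-12-methoxypodocarpa-8,12-diene-1,6-diyl diacetate
Product: 18 (1S,5R,6S,10R)-12-oxopodocarp-8-ene-1,6-diyl diacetate
Conditions: oxalic acid (aq.), MeOH/THF, rt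
Reagents that add atoms: water, O
Why: Mild acid hydrolysis of the methyl enol ether (protonation at C13, then loss of methanol) should give the β,γ-unsaturated ketone without moving C8=C9 into conjugation; the acetates are stable.

Step 14
Reactants: 18 (1S,5R,6S,10R)-12-oxopodocarp-8-ene-1,6-diyl diacetate; 19 3-(trimethylsilyl)propynal
Product: 21 (11S)-11-[(1S)-1-hydroxy-3-(trimethylsilyl)prop-2-yn-1-yl]-12-oxopodocarp-8-ene-1,6-diyl diacetate, via lithium dienolate 20 (not isolated)
Conditions: LiHMDS (1.05 equiv), THF, −78 °C; then 19, −78 °C; AcOH quench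
Reagents that add atoms: none
Why: Lithium aldol addition through the conjugated dienolate; LiHMDS removes the doubly activated C11 proton and not the acetate protons, the dienolate reacts at its α-carbon C11 on the face opposite the axial C20 methyl (sets C11), and in the closed Zimmerman–Traxler chair the slim alkynyl group should take the axial site over ring C because the equatorial site runs into C1 and its acetate, which gives the 15S carbinol.

Step 15
Reactants: 21 (11S)-11-[(1S)-1-hydroxy-3-(trimethylsilyl)prop-2-yn-1-yl]-12-oxopodocarp-8-ene-1,6-diyl diacetate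
Product: 22 (11S)-11-[(1S)-1-(tert-butyldimethylsilyloxy)-3-(trimethylsilyl)prop-2-yn-1-yl]-12-oxopodocarp-8-ene-1,6-diyl diacetate
Conditions: TBSOTf, 2,6-lutidine, CH2Cl2, −78 °C
Reagents that add atoms: tert-butyldimethylsilyl triflate, CC(C)(C)[Si](C)(C)OS(=O)(=O)C(F)(F)F
Why: Silyl triflate protection of the aldol hydroxyl at low temperature with a hindered base, the standard way to cap a β-hydroxy ketone without retro-aldol or elimination.

Step 16
Reactants: 22 (11S)-11-[(1S)-1-(tert-butyldimethylsilyloxy)-3-(trimethylsilyl)prop-2-yn-1-yl]-12-oxopodocarp-8-ene-1,6-diyl diacetate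
Product: 23 (11S)-11-[(1S)-1-(tert-butyldimethylsilyloxy)prop-2-yn-1-yl]-12-oxopodocarp-8-ene-1,6-diyl diacetate
Conditions: AgNO3 (0.2 equiv), acetone/H2O, rt, dark
Reagents that add atoms: none
Why: Silver(I)-catalysed protodesilylation of the alkynylsilane; the neutral conditions should leave the acetates, the O-silyl ether and the β,γ-enone untouched, which carbonate in methanol would not.

Step 17
Reactants: 23 (11S)-11-[(1S)-1-(tert-butyldimethylsilyloxy)prop-2-yn-1-yl]-12-oxopodocarp-8-ene-1,6-diyl diacetate
Product: 25 (11S)-12-(tert-butyldimethylsilyloxy)-11-[(1S)-1-(tert-butyldimethylsilyloxy)prop-2-yn-1-yl]podocarpa-8,12-diene-1,6-diyl diacetate, via lithium enolate 24 (not isolated)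
Conditions: LiHMDS (1.05 equiv), THF, −78 °C; then TBSOTf, −78 °C; Et3N, pH 7 buffer
Reagents that add atoms: tert-butyldimethylsilyl triflate, CC(C)(C)[Si](C)(C)OS(=O)(=O)C(F)(F)F
Why: Kinetic enolate formation and O-silylation; the axial C13 proton is removed while the C11 proton, which lies near the carbonyl plane because the side chain is axial, is not, LiHMDS is too weak to enolise the acetates and is kept near one equivalent to limit alkyne metalation, so the C12=C13 enol ether should result and β-elimination of the C15 silyloxy group is avoided. The TBS enol ether is chosen because it survives the methanol of step 18.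

Step 18
Reactants: 25 (11S)-12-(tert-butyldimethylsilyloxy)-11-[(1S)-1-(tert-butyldimethylsilyloxy)prop-2-yn-1-yl]podocarpa-8,12-diene-1,6-diyl diacetate
Product: 26 ring D-closed ketone: 1,6-diacetoxy-15-(tert-butyldimethylsilyloxy)-12-oxo compound with C8=C9 and the C16=C17 methylene (15S, silyloxy exo, toward C12)
Conditions: Ph3PAuCl (10 mol %), AgBF4 (10 mol %), CH2Cl2/MeOH (10:1), rt
Reagents that add atoms: none
Why: Cationic gold(I) binds the terminal C16≡C17 alkyne and C13 of the silyl enol ether adds anti to gold at the internal carbon C16; methanol takes the silyl group from the silyloxocarbenium ion and the proton released cleaves the C17–Au bond, leaving the C12 ketone and the C16=C17 methylene. The closest known reaction type is the gold(I)-catalysed carbocyclisation of silyl enol ethers onto alkynes (a Conia-ene-type reaction), which is established for bridged bicyclo[3.2.1]octanones. Ring D (C11–C15–C16–C13–C12) closes in the 5-exo-dig mode. The one new stereocentre, C13, is fixed by the tether: the chain stands axial on C11 on the face away from C20 and can reach C13 only on that face, so C13–C16 forms cis to C11–C15 as the bridge requires. The step needs attack of C13 at C16 in preference to 6-endo closure at C17 and to capture of the alkyne by the C8=C9 alkene; Markovnikov activation of a terminal alkyne, the far higher nucleophilicity of the enol ether carbon, and the fact that C9 would have to become a second quaternary centre should secure this, and the site of the nucleophile is already built into 25 as the C12=C13 enol ether. The product ketone lies between two bridgeheads and cannot enolise, so C11 and C13 are safe afterwards.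

Step 19
Reactants: 26 ring D-closed ketone
Product: 27 12-alcohol: 1,6-diacetoxy-15-(tert-butyldimethylsilyloxy)-12-hydroxy compound (C12 hydroxyl on the side of the C15–C16 bridge)
Conditions: NaBH4, MeOH, −20 to 0 °C
Reagents that add atoms: none
Why: Borohydride reduction of the bridging ketone; the face toward the C15–C16 bridge is covered by the exo C15 silyloxy group, so hydride should come from the side of the C8=C9 bridge (as in 7-norbornenone), which puts the C12 hydroxyl on the side of the C15–C16 bridge, and the acetates survive at low temperature.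

Step 20
Reactants: 27 12-alcohol
Product: 28 12,15-diol: 1,6-diacetoxy-12,15-dihydroxy compound with the C16=C17 methylene
Conditions: HF·pyridine, pyridine, THF, 0 °C to rt
Reagents that add atoms: none
Why: Buffered HF desilylation of the allylic silyl ether; acetates and the exocyclic alkene are stable, and a silyl shift between O15 and O12 would be harmless since both oxygens end free.

Step 21
Reactants: 28 12,15-diol
Product: 29 1alpha,6alpha-diacetoxyjungermannenone C
Conditions: activated MnO2, CH2Cl2, rt
Reagents that add atoms: none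
Why: Manganese dioxide oxidises only the allylic C15 alcohol to the α-methylene ketone; the C12 alcohol is not allylic and stays, and the neutral conditions avoid retro-aldol cleavage of the β-hydroxy ketone.

## Compound list

1 | 2-methylcyclohexane-1,3-dione | CC1C(=O)CCCC1=O | starting material
2 | 3-bromoanisole | COc1cccc(Br)c1 | starting material
3 | 2-(3-methoxyphenyl)-2-methylcyclohexane-1,3-dione | COc1cccc(c1)C1(C)C(=O)CCCC1=O | intermediate
4 | (2R,3R)-3-hydroxy-2-(3-methoxyphenyl)-2-methylcyclohexan-1-one (hydroxyl cis to aryl) | O=C1CCC[C@@H](O)[C@@]1(C)c1cccc(OC)c1 | intermediate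
5 | (2R,3R)-3-(tert-butyldimethylsilyloxy)-2-(3-methoxyphenyl)-2-methylcyclohexan-1-one | O=C1CCC[C@@H](O[Si](C)(C)C(C)(C)C)[C@@]1(C)c1cccc(OC)c1 | intermediate
6 | (2R,3R)-3-(tert-butyldimethylsilyloxy)-2-(3-methoxyphenyl)-2,6-dimethylcyclohexan-1-one (both C6 epimers) | O=C1C(C)CC[C@@H](O[Si](C)(C)C(C)(C)C)[C@@]1(C)c1cccc(OC)c1 | intermediate
7 | (2R,3R)-3-(tert-butyldimethylsilyloxy)-2-(3-methoxyphenyl)-2,6,6-trimethylcyclohexan-1-one | O=C1C(C)(C)CC[C@@H](O[Si](C)(C)C(C)(C)C)[C@@]1(C)c1cccc(OC)c1 | intermediate
8 | vinylmagnesium bromide | C=C[Mg]Br | starting material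
9 | (2R,3R)-3-(tert-butyldimethylsilyloxy)-2-(3-methoxyphenyl)-2,6,6-trimethyl-1-vinylcyclohexan-1-ol (carbinol centre not controlled) | C=CC1(O)C(C)(C)CC[C@@H](O[Si](C)(C)C(C)(C)C)[C@@]1(C)c1cccc(OC)c1 | intermediate
10 | (1R)-1-(tert-butyldimethylsilyloxy)-12-methoxypodocarpa-5,8,11,13-tetraene (C1–O trans to C20) | COc1ccc2CC=C3C(C)(C)CC[C@@H](O[Si](C)(C)C(C)(C)C)[C@@]3(C)c2c1 | intermediate
11 | C6 alkylborane of 10 (boron on C6 and hydrogen on C5, both trans to C20) | COc1ccc2C[C@@H](B)[C@@H]3C(C)(C)CC[C@@H](O[Si](C)(C)C(C)(C)C)[C@@]3(C)c2c1 | intermediate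
12 | (1R,5R,6R,10R)-1-(tert-butyldimethylsilyloxy)-12-methoxypodocarpa-8,11,13-trien-6-ol | COc1ccc2C[C@@H](O)[C@@H]3C(C)(C)CC[C@@H](O[Si](C)(C)C(C)(C)C)[C@@]3(C)c2c1 | intermediate
13 | (1R,5R,6R,10R)-12-methoxypodocarpa-8,11,13-triene-1,6-diol | COc1ccc2C[C@@H](O)[C@@H]3C(C)(C)CC[C@@H](O)[C@@]3(C)c2c1 | intermediate
14 | (5R,10R)-12-methoxypodocarpa-8,11,13-triene-1,6-dione | COc1ccc2CC(=O)[C@@H]3C(C)(C)CCC(=O)[C@@]3(C)c2c1 | intermediate
15 | (1S,5R,6S,10R)-12-methoxypodocarpa-8,11,13-triene-1,6-diol | COc1ccc2C[C@H](O)[C@@H]3C(C)(C)CC[C@H](O)[C@@]3(C)c2c1 | intermediate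
16 | (1S,5R,6S,10R)-12-methoxypodocarpa-8,12-diene-1,6-diol | C1C2=C(C[C@H](O)[C@@H]3C(C)(C)CC[C@H](O)[C@@]23C)CC=C1OC | intermediate
17 | (1S,5R,6S,10R)-12-methoxypodocarpa-8,12-diene-1,6-diyl diacetate | C1C2=C(C[C@H](OC(C)=O)[C@@H]3C(C)(C)CC[C@H](OC(C)=O)[C@@]23C)CC=C1OC | intermediate
18 | (1S,5R,6S,10R)-12-oxopodocarp-8-ene-1,6-diyl diacetate | C1C2=C(C[C@H](OC(C)=O)[C@@H]3C(C)(C)CC[C@H](OC(C)=O)[C@@]23C)CCC1=O | intermediate
19 | 3-(trimethylsilyl)propynal | C[Si](C)(C)C#CC=O | starting material
20 | lithium 8,11-dien-12-olate of 18 (conjugated dienolate) | [Li]OC1=CC2=C(C[C@H](OC(C)=O)[C@@H]3C(C)(C)CC[C@H](OC(C)=O)[C@@]23C)CC1 | intermediate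
21 | (11S)-11-[(1S)-1-hydroxy-3-(trimethylsilyl)prop-2-yn-1-yl]-12-oxopodocarp-8-ene-1,6-diyl diacetate (side chain on C11 trans to C20) | C[Si](C)(C)C#C[C@@H](O)[C@@H]1C2=C(C[C@H](OC(C)=O)[C@@H]3C(C)(C)CC[C@H](OC(C)=O)[C@@]23C)CCC1=O | intermediate
22 | (11S)-11-[(1S)-1-(tert-butyldimethylsilyloxy)-3-(trimethylsilyl)prop-2-yn-1-yl]-12-oxopodocarp-8-ene-1,6-diyl diacetate | C[Si](C)(C)C#C[C@@H](O[Si](C)(C)C(C)(C)C)[C@@H]1C2=C(C[C@H](OC(C)=O)[C@@H]3C(C)(C)CC[C@H](OC(C)=O)[C@@]23C)CCC1=O | intermediate
23 | (11S)-11-[(1S)-1-(tert-butyldimethylsilyloxy)prop-2-yn-1-yl]-12-oxopodocarp-8-ene-1,6-diyl diacetate | C#C[C@@H](O[Si](C)(C)C(C)(C)C)[C@@H]1C2=C(C[C@H](OC(C)=O)[C@@H]3C(C)(C)CC[C@H](OC(C)=O)[C@@]23C)CCC1=O | intermediate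
24 | lithium 12-en-12-olate of 23 (C12=C13 enolate) | C#C[C@@H](O[Si](C)(C)C(C)(C)C)[C@@H]1C2=C(C[C@H](OC(C)=O)[C@@H]3C(C)(C)CC[C@H](OC(C)=O)[C@@]23C)CC=C1O[Li] | intermediate
25 | (11S)-12-(tert-butyldimethylsilyloxy)-11-[(1S)-1-(tert-butyldimethylsilyloxy)prop-2-yn-1-yl]podocarpa-8,12-diene-1,6-diyl diacetate (key-step precursor) | C#C[C@@H](O[Si](C)(C)C(C)(C)C)[C@@H]1C2=C(C[C@H](OC(C)=O)[C@@H]3C(C)(C)CC[C@H](OC(C)=O)[C@@]23C)CC=C1O[Si](C)(C)C(C)(C)C | intermediate
26 | ring D-closed ketone: 1,6-diacetoxy-15-(tert-butyldimethylsilyloxy)-12-oxo compound with C8=C9 and C16=C17 methylene (key-step product) | C=C1[C@@H](O[Si](C)(C)C(C)(C)C)[C@@H]2C3=C(C[C@H](OC(C)=O)[C@@H]4C(C)(C)CC[C@H](OC(C)=O)[C@@]34C)C[C@H]1C2=O | intermediate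
27 | 12-alcohol: 1,6-diacetoxy-15-(tert-butyldimethylsilyloxy)-12-hydroxy compound (12-OH on the side of the C15–C16 bridge) | C=C1[C@@H](O[Si](C)(C)C(C)(C)C)[C@@H]2C3=C(C[C@H](OC(C)=O)[C@@H]4C(C)(C)CC[C@H](OC(C)=O)[C@@]34C)C[C@H]1[C@@H]2O | intermediate
28 | 12,15-diol: 1,6-diacetoxy-12,15-dihydroxy compound with C16=C17 methylene | C=C1[C@@H](O)[C@@H]2C3=C(C[C@H](OC(C)=O)[C@@H]4C(C)(C)CC[C@H](OC(C)=O)[C@@]34C)C[C@H]1[C@@H]2O | intermediate
29 | 1alpha,6alpha-diacetoxyjungermannenone C | C=C1C(=O)[C@@H]2C3=C(C[C@H](OC(C)=O)[C@@H]4C(C)(C)CC[C@H](OC(C)=O)[C@@]34C)C[C@H]1[C@@H]2O | target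

## Summary

Total step count: 21. Longest linear sequence: 21 steps (1 to 29); 2, 8 and 19 enter as bought side components.

Steps most likely to fail:

Step 18 (gold cyclisation). The enol silane may be protodesilylated by the methanol before it cyclises, or the activated alkyne may be captured by the C8=C9 alkene instead of C13. The fallback sets out from 23 and comes back at 26. Semi-hydrogenation of 23 (H2, Lindlar catalyst, quinoline) would give the vinyl ketone F1. Kinetic enolisation and silylation as in step 17 would give the silyl enol ether F2. Palladium(II) acetate in acetonitrile (or catalytic in DMSO under oxygen) would then close ring D by oxidative cycloalkenylation: the palladium enolate at C13 adds 5-exo across the vinyl group and β-hydride elimination from C16 leaves the C16=C17 methylene, giving 26.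

Step 17 (regioselective enol silane). Enolisation may go toward C11 and be followed by β-elimination of the C15 silyloxy group, or the base may metalate the alkyne C–H and lead to C-silylation. The fallback sets out from 23 and comes back at 26 without strong base and without 25. 23 would be treated with catalytic pyrrolidine and a copper(I) triflate/triphenylphosphine catalyst. The amine condenses on the less hindered side to the C12=C13 enamine F3, which adds to the copper-bound alkyne in the same 5-exo-dig sense, and hydrolysis on work-up gives 26.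

Step 5 (vinyl addition). The doubly neopentyl carbonyl may simply not accept the nucleophile, with recovery of 7. The fallback sets out from 7 and comes back at 9. Ethynylmagnesium bromide with cerium chloride, a much slimmer sp nucleophile, would give the ethynyl carbinol F4, and Lindlar semi-hydrogenation would then give 9.

Further compounds
F1 | step 18 | (11S)-11-[(1R)-1-(tert-butyldimethylsilyloxy)prop-2-en-1-yl]-12-oxopodocarp-8-ene-1,6-diyl diacetate | C=C[C@@H](O[Si](C)(C)C(C)(C)C)[C@@H]1C2=C(C[C@H](OC(C)=O)[C@@H]3C(C)(C)CC[C@H](OC(C)=O)[C@@]23C)CCC1=O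
F2 | step 18 | C12=C13 tert-butyldimethylsilyl enol ether of F1 | C=C[C@@H](O[Si](C)(C)C(C)(C)C)[C@@H]1C2=C(C[C@H](OC(C)=O)[C@@H]3C(C)(C)CC[C@H](OC(C)=O)[C@@]23C)CC=C1O[Si](C)(C)C(C)(C)C
F3 | step 17 | C12=C13 pyrrolidine enamine of 23 | C#C[C@@H](O[Si](C)(C)C(C)(C)C)[C@@H]1C2=C(C[C@H](OC(C)=O)[C@@H]3C(C)(C)CC[C@H](OC(C)=O)[C@@]23C)CC=C1N1CCCC1
F4 | step 5 | (2R,3R)-3-(tert-butyldimethylsilyloxy)-1-ethynyl-2-(3-methoxyphenyl)-2,6,6-trimethylcyclohexan-1-ol (carbinol centre not controlled) | C#CC1(O)C(C)(C)CC[C@@H](O[Si](C)(C)C(C)(C)C)[C@@]1(C)c1cccc(OC)c1
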